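**Strategy.** The polyene is cut at the C14–C15 single bond (carotenoid numbering), which is flanked by the methyl-branched, trisubstituted C13=C14 alkene of the open chain; ring A, the hydroxycyclohexene, is a spectator. That alkene is read as the syn-methylmetalation product of a terminal alkyne. In one flask, a ring A trienyne ending in C13≡C14–H is carboaluminated (Me3Al, Cp2ZrCl2), which installs the C13 methyl group and the 13E geometry, and the resulting C14 alkenylalane is cross-coupled under palladium and zinc catalysis with a C15–C8' tetraenyl iodide. The precursor therefore lacks both the C13 methyl group and the C13=C14 double bond: three components, two C–C bonds, one operation.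

Key step: step 15

Remarks on the chemistry:
- Numbering: ring A is C1 (CMe2), C2, C3 (CHOH), C4, C5, C6 (CH carrying the chain); the chain runs C7–C15, then C15'–C8' (the CH2OH carbon).
- Assumption: (R)-α-ionone of high enantiomeric purity and isomerically pure (E)-3-methylpent-2-en-4-yn-1-ol are taken as purchasable.
- TBS = tert-butyldimethylsilyl.

**Ring A and the left-hand trienyne**

Step 1
Reactants: 1 (R)-α-ionone
Product: 2 2-methyl-2-[(E)-2-[(1R)-2,6,6-trimethylcyclohex-2-en-1-yl]ethenyl]-1,3-dioxolane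
Conditions: TMSOCH2CH2OTMS, TMSOTf (cat.), CH2Cl2, −78 °C
Reagents that add atoms: 1,2-bis(trimethylsilyloxy)ethane C[Si](C)(C)OCCO[Si](C)(C)C
Why: Noyori ketalisation under aprotic, kinetic conditions masks the C9 ketone as a base-stable dioxolane without moving the C7=C8 alkene or touching the C6 stereocentre.

Step 2
Reactants: 2 (R)-α-ionone ethylene ketal
Product: 3 (4R)-3,5,5-trimethyl-4-[(E)-2-(2-methyl-1,3-dioxolan-2-yl)ethenyl]cyclohex-2-en-1-one
Conditions: t-BuOOH, dirhodium tetrakis(caprolactamate) Rh2(cap)4 (cat.), K2CO3, CH2Cl2, rt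
Reagents that add atoms: tert-butyl hydroperoxide CC(C)(C)OO
Why: Catalytic allylic C–H oxidation should convert the only unhindered ring allylic methylene (C3, next to C4=C5) into the enone, the tertiary C6–H being shielded by the gem-dimethyl group and the side chain.

Step 3
Reactants: 3 3-oxo ketal
Product: 5 (E)-4-[(1R,4R)-4-hydroxy-2,6,6-trimethylcyclohex-2-en-1-yl]but-3-en-2-one ((3R,6R)-3-hydroxy-α-ionone), via hydroxy ketal 4 (not isolated)
Conditions: LiBH(s-Bu)3, THF, −78 °C; then 1 M HCl (aq), 0 °C → rt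
Reagents that add atoms: water O
Why: 1,2-Reduction of the β,β-disubstituted cyclohexenone by the bulky borohydride should occur on the half-chair with the C6 side chain pseudoaxial, from the face away from the axial C1 methyl group, placing the new C3 hydroxyl trans to the side chain (3R), and the acidic quench hydrolyses the allylic dioxolane.

Step 4
Reactants: 5 (3R,6R)-3-hydroxy-α-ionone
Product: 6 (E)-4-[(1R,4R)-4-(tert-butyldimethylsilyloxy)-2,6,6-trimethylcyclohex-2-en-1-yl]but-3-en-2-one
Conditions: TBSCl, imidazole, DMF, rt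
Reagents that add atoms: tert-butyldimethylsilyl chloride CC(C)(C)[Si](C)(C)Cl
Why: Standard imidazole-mediated silylation protects the secondary allylic alcohol against the amide base and the alanes used later.

Step 5
Reactants: 6 silyl ether ketone
Product: 8 tert-butyl-[[(1R,4R)-4-[(E)-but-1-en-3-ynyl]-3,5,5-trimethylcyclohex-2-en-1-yl]oxy]dimethylsilane, via enol phosphate 7 (not isolated)
Conditions: LiN(i-Pr)2, THF, −78 °C; ClP(O)(OEt)2, −78 °C → rt; then LiN(i-Pr)2 (excess), −78 °C → rt; NH4Cl (aq)
Reagents that add atoms: none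
Why: Negishi's methyl ketone to terminal alkyne conversion: kinetic enolisation at the methyl group (not at the γ C6–H), O-phosphorylation and amide-induced elimination of diethyl phosphate give the C9≡C10 alkyne.

Step 6
Reactants: 9 (E)-1,2-dichloroethene (excess); 10 ethynyltrimethylsilane
Product: 11 (E)-1-chloro-4-(trimethylsilyl)but-1-en-3-yne
Conditions: Pd(PPh3)4 (cat.), CuI (cat.), n-BuNH2, Et2O, rt
Reagents that add atoms: none
Why: Sonogashira mono-alkynylation of the dichloroalkene proceeds with retention of the E geometry, and the excess of 9 suppresses the second coupling.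

Step 7
Reactants: 8 ring A enyne; 11 chloroenyne
Product: 13 tert-butyl-dimethyl-[[(1R,4R)-3,5,5-trimethyl-4-[(1E,3E,5E)-3-methyl-8-(trimethylsilyl)octa-1,3,5-trien-7-ynyl]cyclohex-2-en-1-yl]oxy]silane, via alkenylalane 12 (not isolated)
Conditions: Me3Al, Cp2ZrCl2 (cat.), (CH2Cl)2, rt; evaporate excess Me3Al; then 11, Pd(P(t-Bu)3)2 (cat.), ZnCl2 (cat.), THF/DMF, rt → 50 °C
Reagents that add atoms: trimethylaluminium C[Al](C)C
Why: Negishi zirconium-catalysed syn-methylalumination of the terminal alkyne sets the C9 methyl group and the 9E alkene, and palladium/zinc-catalysed cross-coupling of the alane with the activated alkenyl chloride forms C10–C11 with retention.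

Step 8
Reactants: 13 silylated trienyne
Product: 14 tert-butyl-dimethyl-[[(1R,4R)-3,5,5-trimethyl-4-[(1E,3E,5E)-3-methylocta-1,3,5-trien-7-ynyl]cyclohex-2-en-1-yl]oxy]silane
Conditions: K2CO3 (cat.), MeOH/THF, rt
Reagents that add atoms: none
Why: Methanolysis cleaves the alkynyl C–Si bond selectively, and the TBS ether is stable to carbonate in methanol.

**Right-hand tetraenyl iodide**

Step 9
Reactants: 15 prop-2-yn-1-ol
Product: 17 (E)-3-iodo-2-methylprop-2-en-1-ol, via alkenylalane 16 (not isolated)
Conditions: Me3Al (excess), Cp2ZrCl2, CH2Cl2, 0 °C → rt; then I2, THF, −30 → 0 °C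
Reagents that add atoms: trimethylaluminium C[Al](C)C; iodine II
Why: Negishi carboalumination of the aluminium propargyl alkoxide adds Me–Al syn with methyl at the internal carbon, and iodinolysis with retention gives the E iodide that carries C8', C9' (with its methyl) and C10'.

Step 10
Reactants: 17 iodo alcohol
Product: 18 tert-butyl-[(E)-3-iodo-2-methylprop-2-enoxy]dimethylsilane
Conditions: TBSCl, imidazole, CH2Cl2, rt
Reagents that add atoms: tert-butyldimethylsilyl chloride CC(C)(C)[Si](C)(C)Cl
Why: Standard silylation differentiates the C8' oxygen from the C15' alcohol that is oxidised later.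

Step 11
Reactants: 19 (E)-3-methylpent-2-en-4-yn-1-ol
Product: 20 (2E,4E)-3-methyl-5-(tributylstannyl)penta-2,4-dien-1-ol
Conditions: Bu3SnH, PdCl2(PPh3)2 (cat.), THF, 0 °C
Reagents that add atoms: tributyltin hydride CCCC[SnH](CCCC)CCCC
Why: Palladium-catalysed syn hydrostannation of the terminal alkyne of an E-enynol places tin at the distal carbon and gives the E alkenylstannane.

Step 12
Reactants: 20 stannyl dienol; 18 silylated iodide
Product: 21 (2E,4E,6E)-8-(tert-butyldimethylsilyloxy)-3,7-dimethylocta-2,4,6-trien-1-ol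
Conditions: PdCl2(MeCN)2 (cat.), DMF, rt, dark
Reagents that add atoms: none
Why: Stille alkenyl–alkenyl coupling forms C10'–C11' with retention of both alkene geometries and tolerates the free allylic alcohol.

Step 13
Reactants: 21 trienol
Product: 22 (2E,4E,6E)-8-(tert-butyldimethylsilyloxy)-3,7-dimethylocta-2,4,6-trienal
Conditions: MnO2, CH2Cl2, rt, dark
Reagents that add atoms: none
Why: Manganese dioxide oxidises the free allylic alcohol chemoselectively to the trienal without isomerisation, and the silyl ether is untouched.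

Step 14
Reactants: 22 trienal
Product: 23 tert-butyl-[(2E,4E,6E,8E)-9-iodo-2,6-dimethylnona-2,4,6,8-tetraenoxy]dimethylsilane
Conditions: CHI3, CrCl2, THF, 0 °C → rt, dark
Reagents that add atoms: iodoform IC(I)I
Why: Takai olefination with the geminal dichromium carbenoid from iodoform converts the aldehyde into the E alkenyl iodide, creating the C15=C15' alkene.

**Fragment union and deprotection**

Step 15
Reactants: 14 ring A trienyne; 23 tetraenyl iodide
Product: 25 tert-butyl-[(2E,4E,6E,8E,10E,12E,14E,16E)-17-[(1R,4R)-4-(tert-butyldimethylsilyloxy)-2,6,6-trimethylcyclohex-2-en-1-yl]-2,6,11,15-tetramethylheptadeca-2,4,6,8,10,12,14,16-octaenoxy]dimethylsilane, via alkenylalane 24 (not isolated)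
Conditions: Me3Al, Cp2ZrCl2 (cat.), (CH2Cl)2, rt; evaporate excess Me3Al; then 23, Pd2(dba)3 (cat.), P(2-furyl)3, ZnCl2 (cat.), THF/DMF, rt, dark
Reagents that add atoms: trimethylaluminium C[Al](C)C
Why: Cp2ZrCl2 and Me3Al form a methylzirconocene–chloroaluminate pair that adds Me–metal syn across the terminal C13≡C14 alkyne of 14, methyl to the internal C13 and metal to C14, giving alkenylalane 24; zerovalent palladium then inserts into the C15–I bond of 23 with retention, the alkenyl group passes from aluminium via zinc to palladium, and reductive elimination forms the C14–C15 bond. The closest known reaction type is the one-pot Negishi zirconium-catalysed carboalumination followed by palladium- and zinc-catalysed alkenyl–alkenyl cross-coupling of terminal polyenynes. No ring is closed and no stereocentre is created; the controlling element for the new C13=C14 alkene is the syn carbometalation, which fixes it as E, and stereoretentive coupling carries over the four E alkenes of 23. The step needs methyl delivery to C13 only, which the terminal alkyne secures because the metal goes to the less hindered carbon. It needs alkenyl rather than methyl transfer to palladium, which removal of excess Me3Al before the coupling and the faster transmetalation of alkenyl groups secure. It also needs both silyl ethers and the C6 stereocentre to survive, which the neutral, base-free conditions at room temperature allow.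

Step 16
Reactants: 25 bis-silyl ether
Product: 26 (2E,4E,6E,8E,10E,12E,14E,16E)-17-[(1R,4R)-4-hydroxy-2,6,6-trimethylcyclohex-2-en-1-yl]-2,6,11,15-tetramethylheptadeca-2,4,6,8,10,12,14,16-octaen-1-ol
Conditions: Bu4NF, THF, 0 °C → rt, dark, argon
Reagents that add atoms: none
Why: Fluoride cleaves the primary and the secondary allylic Si–O bonds under non-acidic conditions that should leave the octaene and both stereocentres unchanged.

**Compound list**

1 | (R)-α-ionone, (E)-4-[(1R)-2,6,6-trimethylcyclohex-2-en-1-yl]but-3-en-2-one | CC1=CCCC(C)(C)[C@H]1/C=C/C(C)=O | starting material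
2 | 2-methyl-2-[(E)-2-[(1R)-2,6,6-trimethylcyclohex-2-en-1-yl]ethenyl]-1,3-dioxolane | CC1=CCCC(C)(C)[C@H]1/C=C/C2(C)OCCO2 | intermediate
3 | (4R)-3,5,5-trimethyl-4-[(E)-2-(2-methyl-1,3-dioxolan-2-yl)ethenyl]cyclohex-2-en-1-one | CC1=CC(=O)CC(C)(C)[C@H]1/C=C/C2(C)OCCO2 | intermediate
4 | (1R,4R)-3,5,5-trimethyl-4-[(E)-2-(2-methyl-1,3-dioxolan-2-yl)ethenyl]cyclohex-2-en-1-ol (trans-hydroxy ketal, formed as its lithium alkoxide) | CC1=C[C@H](O)CC(C)(C)[C@H]1/C=C/C2(C)OCCO2 | intermediate (not isolated)
5 | (E)-4-[(1R,4R)-4-hydroxy-2,6,6-trimethylcyclohex-2-en-1-yl]but-3-en-2-one | CC1=C[C@H](O)CC(C)(C)[C@H]1/C=C/C(C)=O | intermediate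
6 | (E)-4-[(1R,4R)-4-(tert-butyldimethylsilyloxy)-2,6,6-trimethylcyclohex-2-en-1-yl]but-3-en-2-one | CC1=C[C@H](O[Si](C)(C)C(C)(C)C)CC(C)(C)[C@H]1/C=C/C(C)=O | intermediate
7 | [(E)-4-[(1R,4R)-4-(tert-butyldimethylsilyloxy)-2,6,6-trimethylcyclohex-2-en-1-yl]buta-1,3-dien-2-yl] diethyl phosphate | CC1=C[C@H](O[Si](C)(C)C(C)(C)C)CC(C)(C)[C@H]1/C=C/C(=C)OP(=O)(OCC)OCC | intermediate (not isolated)
8 | tert-butyl-[[(1R,4R)-4-[(E)-but-1-en-3-ynyl]-3,5,5-trimethylcyclohex-2-en-1-yl]oxy]dimethylsilane | CC1=C[C@H](O[Si](C)(C)C(C)(C)C)CC(C)(C)[C@H]1/C=C/C#C | intermediate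
9 | (E)-1,2-dichloroethene | Cl/C=C/Cl | starting material
10 | ethynyltrimethylsilane | C#C[Si](C)(C)C | starting material
11 | (E)-1-chloro-4-(trimethylsilyl)but-1-en-3-yne | Cl/C=C/C#C[Si](C)(C)C | intermediate
12 | dimethyl[(1E,3E)-4-[(1R,4R)-4-(tert-butyldimethylsilyloxy)-2,6,6-trimethylcyclohex-2-en-1-yl]-2-methylbuta-1,3-dienyl]alane | CC1=C[C@H](O[Si](C)(C)C(C)(C)C)CC(C)(C)[C@H]1/C=C/C(C)=C/[Al](C)C | intermediate (not isolated)
13 | tert-butyl-dimethyl-[[(1R,4R)-3,5,5-trimethyl-4-[(1E,3E,5E)-3-methyl-8-(trimethylsilyl)octa-1,3,5-trien-7-ynyl]cyclohex-2-en-1-yl]oxy]silane | CC1=C[C@H](O[Si](C)(C)C(C)(C)C)CC(C)(C)[C@H]1/C=C/C(C)=C/C=C/C#C[Si](C)(C)C | intermediate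
14 | tert-butyl-dimethyl-[[(1R,4R)-3,5,5-trimethyl-4-[(1E,3E,5E)-3-methylocta-1,3,5-trien-7-ynyl]cyclohex-2-en-1-yl]oxy]silane | CC1=C[C@H](O[Si](C)(C)C(C)(C)C)CC(C)(C)[C@H]1/C=C/C(C)=C/C=C/C#C | intermediate
15 | prop-2-yn-1-ol | C#CCO | starting material
16 | dimethylaluminium (E)-3-(dimethylalumanyl)-2-methylprop-2-en-1-olate | C[Al](C)OC/C(C)=C/[Al](C)C | intermediate (not isolated)
17 | (E)-3-iodo-2-methylprop-2-en-1-ol | OC/C(C)=C/I | intermediate
18 | tert-butyl-[(E)-3-iodo-2-methylprop-2-enoxy]dimethylsilane | CC(C)(C)[Si](C)(C)OC/C(C)=C/I | intermediate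
19 | (E)-3-methylpent-2-en-4-yn-1-ol | C#C/C(C)=C/CO | starting material
20 | (2E,4E)-3-methyl-5-(tributylstannyl)penta-2,4-dien-1-ol | CCCC[Sn](CCCC)(CCCC)/C=C/C(C)=C/CO | intermediate
21 | (2E,4E,6E)-8-(tert-butyldimethylsilyloxy)-3,7-dimethylocta-2,4,6-trien-1-ol | OC/C=C(C)/C=C/C=C(\C)CO[Si](C)(C)C(C)(C)C | intermediate
22 | (2E,4E,6E)-8-(tert-butyldimethylsilyloxy)-3,7-dimethylocta-2,4,6-trienal | O=C/C=C(C)/C=C/C=C(\C)CO[Si](C)(C)C(C)(C)C | intermediate
23 | tert-butyl-[(2E,4E,6E,8E)-9-iodo-2,6-dimethylnona-2,4,6,8-tetraenoxy]dimethylsilane | I/C=C/C=C(C)/C=C/C=C(\C)CO[Si](C)(C)C(C)(C)C | intermediate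
24 | dimethyl[(1E,3E,5E,7E)-8-[(1R,4R)-4-(tert-butyldimethylsilyloxy)-2,6,6-trimethylcyclohex-2-en-1-yl]-2,6-dimethylocta-1,3,5,7-tetraenyl]alane | CC1=C[C@H](O[Si](C)(C)C(C)(C)C)CC(C)(C)[C@H]1/C=C/C(C)=C/C=C/C(C)=C/[Al](C)C | intermediate (not isolated)
25 | tert-butyl-[(2E,4E,6E,8E,10E,12E,14E,16E)-17-[(1R,4R)-4-(tert-butyldimethylsilyloxy)-2,6,6-trimethylcyclohex-2-en-1-yl]-2,6,11,15-tetramethylheptadeca-2,4,6,8,10,12,14,16-octaenoxy]dimethylsilane | CC1=C[C@H](O[Si](C)(C)C(C)(C)C)CC(C)(C)[C@H]1/C=C/C(C)=C/C=C/C(C)=C/C=C/C=C(C)/C=C/C=C(\C)CO[Si](C)(C)C(C)(C)C | intermediate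
26 | (2E,4E,6E,8E,10E,12E,14E,16E)-17-[(1R,4R)-4-hydroxy-2,6,6-trimethylcyclohex-2-en-1-yl]-2,6,11,15-tetramethylheptadeca-2,4,6,8,10,12,14,16-octaen-1-ol, CNP0292981.1 | CC1=C[C@H](O)CC(C)(C)[C@H]1/C=C/C(C)=C/C=C/C(C)=C/C=C/C=C(C)/C=C/C=C(\C)CO | target

**Step count**

Total: 16 steps. Longest linear sequence: 9 steps (1, 2, 3, 4, 5, 7, 8, 15, 16).

**Steps most likely to fail**

1. Step 15. Transfer of the alkenyl group from aluminium to palladium may be slower than methyl transfer, or slower than decomposition and E/Z isomerisation of the light-sensitive tetraenyl iodide in the Lewis acidic medium. The fallback separates the two events and couples under neutral conditions. It sets out from 14 and 22. Alkyne 14 is carboaluminated as before, but the alane is quenched with I2 to give the isolable (13E)-alkenyl iodide F1. Trienal 22 is homologated with Bu3SnCHBr2, CrCl2 and LiI (Hodgson variant of the Takai reaction) to the E-tetraenylstannane F2. Stille coupling of F1 with F2 (Pd2(dba)3, AsPh3, N-methylpyrrolidone, rt, dark) forms the same C14–C15 bond and comes back to the route at 25.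

2. Step 7. Insertion of zerovalent palladium into the alkenyl chloride may be too slow, so that the alane is lost by protonation or homocoupling; the amide-base chemistry of step 5 on which it depends could also erode the C6 configuration. The fallback builds the chain by olefination and sets out from 6. Horner–Wadsworth–Emmons reaction with diethyl cyanomethylphosphonate (NaH, THF) and removal of the 9Z isomer should give the dienenitrile F3. Reduction with i-Bu2AlH (toluene, −78 °C, mild aqueous acid) gives the dienal F4. A second Horner–Wadsworth–Emmons reaction with diethyl [3-(trimethylsilyl)prop-2-ynyl]phosphonate (LiN(SiMe3)2, THF, −78 °C) comes back to the route at 13, bypassing steps 5 to 7.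

3. Step 3. Hydride delivery may occur from the wrong face and give the cis alcohol, or the strongly acidic quench may ionise the new allylic alcohol. The fallback corrects the configuration by inversion and sets out from 3. Reduction with NaBH4 and CeCl3 (MeOH, −20 °C) and chromatographic separation give the cis-hydroxy ketal F5. Mitsunobu reaction (4-nitrobenzoic acid, PPh3, diisopropyl azodicarboxylate, THF) inverts C3 to the trans 4-nitrobenzoate F6. Methanolysis (K2CO3, MeOH) comes back to the route at 4, now isolated, which is hydrolysed to 5 with pyridinium tosylate in wet acetone.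

**Further compounds**

F1 | step 15 | tert-butyl-[[(1R,4R)-4-[(1E,3E,5E,7E)-8-iodo-3,7-dimethylocta-1,3,5,7-tetraenyl]-3,5,5-trimethylcyclohex-2-en-1-yl]oxy]dimethylsilane | CC1=C[C@H](O[Si](C)(C)C(C)(C)C)CC(C)(C)[C@H]1/C=C/C(C)=C/C=C/C(C)=C/I
F2 | step 15 | tert-butyl-[(2E,4E,6E,8E)-2,6-dimethyl-9-(tributylstannyl)nona-2,4,6,8-tetraenoxy]dimethylsilane | CCCC[Sn](CCCC)(CCCC)/C=C/C=C(C)/C=C/C=C(\C)CO[Si](C)(C)C(C)(C)C
F3 | step 7 | (2E,4E)-5-[(1R,4R)-4-(tert-butyldimethylsilyloxy)-2,6,6-trimethylcyclohex-2-en-1-yl]-3-methylpenta-2,4-dienenitrile | CC1=C[C@H](O[Si](C)(C)C(C)(C)C)CC(C)(C)[C@H]1/C=C/C(C)=C/C#N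
F4 | step 7 | (2E,4E)-5-[(1R,4R)-4-(tert-butyldimethylsilyloxy)-2,6,6-trimethylcyclohex-2-en-1-yl]-3-methylpenta-2,4-dienal | CC1=C[C@H](O[Si](C)(C)C(C)(C)C)CC(C)(C)[C@H]1/C=C/C(C)=C/C=O
F5 | step 3 | (1S,4R)-3,5,5-trimethyl-4-[(E)-2-(2-methyl-1,3-dioxolan-2-yl)ethenyl]cyclohex-2-en-1-ol | CC1=C[C@@H](O)CC(C)(C)[C@H]1/C=C/C2(C)OCCO2
F6 | step 3 | [(1R,4R)-3,5,5-trimethyl-4-[(E)-2-(2-methyl-1,3-dioxolan-2-yl)ethenyl]cyclohex-2-en-1-yl] 4-nitrobenzoate | CC1=C[C@H](OC(=O)c2ccc(cc2)[N+](=O)[O-])CC(C)(C)[C@H]1/C=C/C2(C)OCCO2
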